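## Retrosynthetic overview

1. Apteniol E is a symmetric diaryl ether whose oxygen carries four ortho methoxy groups. No aryl–O bond is made by coupling: ring A, with both methoxy groups and its propanoate chain, is taken whole from sinapic acid.
2. Feature used: in ring B (C1' bearing the chain, C2' and C6' as CH, C3' and C5' as C–OMe, C4' as the ether carbon), C4' sits between two oxygen-bearing carbons. Ring B is therefore an aromatised, O-methylated 2-aryloxycyclohexane-1,3-dione, and the crowded ArO–C4' bond reduces to O-alkylation of the ring A phenol with a 4-chloroacetoacetate.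
3. Key disconnection: ring B is opened at C1'–C2' (Michael) and C4'–C5' (Claisen) to a 4-aryloxyacetoacetate and dimethyl (E)-hex-2-enedioate, the latter from methyl 4-oxobutanoate by Horner–Wadsworth–Emmons olefination.
4. Ring order: ring A is preformed; ring B is closed in step 5, then decarboxylated, aromatised with iodine in methanol, O-methylated, and the two chain esters are hydrolysed.

Key step: step 5

Assumption: iodine in methanol (step 7) is taken to stop mainly at the monomethyl ether 15 with both chain acids esterified in the flask; any material methylated at both ring B oxygens is already 16 and merges at step 8.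

Remarks: the target has no stereocentre. Compounds 10 and 11 are racemic trans compounds (one enantiomer drawn), and their two stereocentres are erased in steps 6 and 7. The 1,3-diones are drawn in the enol form.

## Route

Step 1
Reactants: 1 sinapic acid
Product: 2 3-(4-hydroxy-3,5-dimethoxyphenyl)propanoic acid
Conditions: H2 (1 atm), 10% Pd/C, MeOH, rt
Reagents that add atoms: none
Why: Heterogeneous catalytic hydrogenation should saturate the cinnamate C=C and leave the arene, the phenol and the aryl methyl ethers untouched.

Step 2
Reactants: 2 3-(4-hydroxy-3,5-dimethoxyphenyl)propanoic acid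
Product: 3 methyl 3-(4-hydroxy-3,5-dimethoxyphenyl)propanoate
Conditions: MeOH, H2SO4 (cat.), reflux
Reagents that add atoms: methanol, CO
Why: Fischer esterification of the unhindered acid; the phenol is not etherified in acidic methanol.

Step 3
Reactants: 3 methyl 3-(4-hydroxy-3,5-dimethoxyphenyl)propanoate; 4 methyl 4-chloroacetoacetate
Product: 5 methyl 4-[2,6-dimethoxy-4-(3-methoxy-3-oxopropyl)phenoxy]-3-oxobutanoate
Conditions: NaH (2.1 equiv), THF/DMF, 0 °C to rt; then 1 M HCl
Reagents that add atoms: none
Why: Williamson ether synthesis, in which the sodium phenoxide of 3 displaces the primary chloride of 4 by SN2 while the second equivalent of NaH holds 4 (and then 5) as the β-keto ester enolate, so that the ketone and active methylene are shielded and no free strong base remains to enolise the chain ester.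

Step 4
Reactants: 6 methyl 4-oxobutanoate; 7 trimethyl phosphonoacetate
Product: 8 dimethyl (E)-hex-2-enedioate
Conditions: NaH, THF, 0 °C; then 6, 0 °C to rt
Reagents that add atoms: none
Why: Horner–Wadsworth–Emmons olefination with a stabilised phosphonate anion, which should give the (E)-enoate.

Step 5
Reactants: 5 methyl 4-[2,6-dimethoxy-4-(3-methoxy-3-oxopropyl)phenoxy]-3-oxobutanoate; 8 dimethyl (E)-hex-2-enedioate
Product: 10 methyl trans-3-[2,6-dimethoxy-4-(3-methoxy-3-oxopropyl)phenoxy]-4-hydroxy-6-(3-methoxy-3-oxopropyl)-2-oxocyclohex-3-ene-1-carboxylate (racemic; enol form), via acyclic Michael adduct 9 (not isolated)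
Conditions: NaOMe (1.5 equiv), MeOH, reflux; then 1 M HCl, 0 °C
Reagents that add atoms: none
Why: Proposed new method: methoxide turns 5 into its β-keto ester enolate, whose doubly activated carbon (future C2') adds to the β-carbon of 8 to form C1'–C2' and place the propanoate chain on C1'; proton transfer in methanol then populates the carbanion at the aryloxy-bearing carbon (future C4'), which attacks the ester that came from the enoate in a Claisen condensation to form C4'–C5'. The closest known reaction is the NaOMe-mediated Michael–Claisen annulation of acetoacetates and 4-alkyl-3-oxo esters with crotonate-type enoates to 2,4-dioxocyclohexanecarboxylates (the dihydroorsellinate synthesis); what is new is an α-aryloxy ketone carbon as the Claisen donor, which the inductive effect of the aryloxy group should make more acidic than the methyl group of the parent case. Ring B closes in a 6-exo-trig mode, and the doubly stabilised 2-aryloxy-1,3-dione enolate is the thermodynamic sink that pulls the reversible sequence forward. The two new stereocentres (the ring carbons bearing CO2Me and the chain) should settle trans by base-mediated equilibration of the acidic C–H next to the ring ester, and both are erased later. The step needs C2' as the Michael donor and C4' as the Claisen donor: the first follows from the acidity gap between the β-keto ester position and the aryloxymethylene, the second from the fact that only C4' reaches the enoate-derived ester through a six-membered transition state, while in methanol the first-formed ester enolate is protonated before it can close a five-membered ring onto the distal chain ester. All esters are methyl esters in methanol, so transesterification changes nothing.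

Step 6
Reactants: 10 methyl trans-3-[2,6-dimethoxy-4-(3-methoxy-3-oxopropyl)phenoxy]-4-hydroxy-6-(3-methoxy-3-oxopropyl)-2-oxocyclohex-3-ene-1-carboxylate
Product: 12 3-[4-[4-(2-carboxyethyl)-2,6-dimethoxyphenoxy]-3-hydroxy-5-oxocyclohex-3-en-1-yl]propanoic acid (enol form of the 2-aryloxy-1,3-dione), via triacid 11 (not isolated)
Conditions: 2 M NaOH aq, 80 °C; then conc. HCl to pH 1, 80 °C
Reagents that add atoms: sodium hydroxide, [Na+].[OH-]
Why: Saponification of all three methyl esters (the dione is protected as its enolate in base) followed by acid-promoted decarboxylation of the β-keto acid; one transient stereocentre leaves with CO2 and the other becomes a non-stereogenic carbon of the symmetric dione.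

Step 7
Reactants: 12 3-[4-[4-(2-carboxyethyl)-2,6-dimethoxyphenoxy]-3-hydroxy-5-oxocyclohex-3-en-1-yl]propanoic acid
Product: 15 methyl 3-[4-[2-hydroxy-6-methoxy-4-(3-methoxy-3-oxopropyl)phenoxy]-3,5-dimethoxyphenyl]propanoate, via enol methyl ether diester 13 (not isolated), via iodo enone 14 (not isolated)
Conditions: I2 (1.1 equiv), MeOH, reflux
Reagents that add atoms: methanol, CO
Why: Iodine-in-methanol oxidative aromatisation of a cyclohexane-1,3-dione: acid-catalysed formation of the vinylogous methyl ester together with Fischer esterification of both chain acids, iodination at the carbon next to the remaining ketone, loss of HI and tautomerisation to the 3-methoxyphenol.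

Step 8
Reactants: 15 methyl 3-[4-[2-hydroxy-6-methoxy-4-(3-methoxy-3-oxopropyl)phenoxy]-3,5-dimethoxyphenyl]propanoate
Product: 16 dimethyl 3,3'-[oxybis(3,5-dimethoxy-4,1-phenylene)]dipropanoate
Conditions: Me2SO4, K2CO3, acetone, reflux
Reagents that add atoms: dimethyl sulfate, COS(=O)(=O)OC
Why: Williamson O-methylation of the remaining phenol under carbonate, which also esterifies any residual chain acid; the esters and the diaryl ether are inert.

Step 9
Reactants: 16 dimethyl 3,3'-[oxybis(3,5-dimethoxy-4,1-phenylene)]dipropanoate
Product: 17 apteniol E, 3,3'-[oxybis(3,5-dimethoxy-4,1-phenylene)]dipropanoic acid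
Conditions: LiOH·H2O, THF/H2O, rt; then 1 M HCl
Reagents that add atoms: lithium hydroxide, [Li+].[OH-]
Why: Saponification of two unhindered methyl esters; aryl methyl ethers and the diaryl ether do not react with aqueous hydroxide.

## Compound list

1 | sinapic acid | COc1cc(/C=C/C(=O)O)cc(OC)c1O | starting material
2 | 3-(4-hydroxy-3,5-dimethoxyphenyl)propanoic acid | COc1cc(CCC(=O)O)cc(OC)c1O | intermediate
3 | methyl 3-(4-hydroxy-3,5-dimethoxyphenyl)propanoate | COC(=O)CCc1cc(OC)c(O)c(OC)c1 | intermediate
4 | methyl 4-chloroacetoacetate | COC(=O)CC(=O)CCl | starting material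
5 | methyl 4-[2,6-dimethoxy-4-(3-methoxy-3-oxopropyl)phenoxy]-3-oxobutanoate | COC(=O)CCc1cc(OC)c(OCC(=O)CC(=O)OC)c(OC)c1 | intermediate
6 | methyl 4-oxobutanoate | COC(=O)CCC=O | starting material
7 | trimethyl phosphonoacetate | COC(=O)CP(=O)(OC)OC | starting material
8 | dimethyl (E)-hex-2-enedioate | COC(=O)/C=C/CCC(=O)OC | intermediate
9 | dimethyl 3-{4-[2,6-dimethoxy-4-(3-methoxy-3-oxopropyl)phenoxy]-1-methoxy-1,3-dioxobutan-2-yl}hexanedioate (acyclic Michael adduct; mixture of diastereomers, configuration not fixed) | COC(=O)CCc1cc(OC)c(OCC(=O)C(C(=O)OC)C(CC(=O)OC)CCC(=O)OC)c(OC)c1 | intermediate (not isolated)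
10 | methyl trans-3-[2,6-dimethoxy-4-(3-methoxy-3-oxopropyl)phenoxy]-4-hydroxy-6-(3-methoxy-3-oxopropyl)-2-oxocyclohex-3-ene-1-carboxylate (racemic, one enantiomer drawn; enol form) | COC(=O)CCc1cc(OC)c(OC2=C(O)C[C@@H](CCC(=O)OC)[C@H](C(=O)OC)C2=O)c(OC)c1 | intermediate
11 | trans-6-(2-carboxyethyl)-3-[4-(2-carboxyethyl)-2,6-dimethoxyphenoxy]-4-hydroxy-2-oxocyclohex-3-ene-1-carboxylic acid (triacid; racemic, one enantiomer drawn) | OC(=O)CCc1cc(OC)c(OC2=C(O)C[C@@H](CCC(=O)O)[C@H](C(=O)O)C2=O)c(OC)c1 | intermediate (not isolated)
12 | 3-[4-[4-(2-carboxyethyl)-2,6-dimethoxyphenoxy]-3-hydroxy-5-oxocyclohex-3-en-1-yl]propanoic acid (enol form of the 2-aryloxy-1,3-dione; the tautomers interconvert, so there is no fixed stereocentre) | OC(=O)CCc1cc(OC)c(OC2=C(O)CC(CCC(=O)O)CC2=O)c(OC)c1 | intermediate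
13 | methyl 3-[4-[2,6-dimethoxy-4-(3-methoxy-3-oxopropyl)phenoxy]-3-methoxy-5-oxocyclohex-3-en-1-yl]propanoate (enol methyl ether diester; racemic) | COC(=O)CCc1cc(OC)c(OC2=C(OC)CC(CCC(=O)OC)CC2=O)c(OC)c1 | intermediate (not isolated)
14 | methyl 3-[4-[2,6-dimethoxy-4-(3-methoxy-3-oxopropyl)phenoxy]-2-iodo-5-methoxy-3-oxocyclohex-4-en-1-yl]propanoate (iodo enone; mixture of diastereomers, configuration not fixed) | COC(=O)CCc1cc(OC)c(OC2=C(OC)CC(CCC(=O)OC)C(I)C2=O)c(OC)c1 | intermediate (not isolated)
15 | methyl 3-[4-[2-hydroxy-6-methoxy-4-(3-methoxy-3-oxopropyl)phenoxy]-3,5-dimethoxyphenyl]propanoate | COC(=O)CCc1cc(OC)c(Oc2c(O)cc(CCC(=O)OC)cc2OC)c(OC)c1 | intermediate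
16 | dimethyl 3,3'-[oxybis(3,5-dimethoxy-4,1-phenylene)]dipropanoate | COC(=O)CCc1cc(OC)c(Oc2c(OC)cc(CCC(=O)OC)cc2OC)c(OC)c1 | intermediate
17 | apteniol E, 3,3'-[oxybis(3,5-dimethoxy-4,1-phenylene)]dipropanoic acid | COc1cc(CCC(=O)O)cc(OC)c1Oc1c(OC)cc(CCC(=O)O)cc1OC | target

## Step count and risks

Total step count: 9. Longest linear sequence: 8 steps (steps 1, 2, 3, 5, 6, 7, 8, 9 from sinapic acid); step 4 is a one-step side branch.

Steps most likely to fail:

**Step 5 (key step).** The aryloxymethylene carbon may not engage as the Claisen donor. The Michael adduct may also be drained through reversible five-membered Dieckmann or aldol closures that involve the distal chain ester, so that ring B does not form cleanly.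

The fallback keeps ring B as a disguised 1,3-dione but makes the hindered C–O bond last, by known chemistry. It sets out from enoate 8 and phenol 3.
- Enoate 8 is condensed with commercial methyl acetoacetate (NaOMe, MeOH, reflux; the established acetoacetate–enoate Michael–Claisen annulation). This should give methyl trans-4-hydroxy-6-(3-methoxy-3-oxopropyl)-2-oxocyclohex-3-ene-1-carboxylate F1.
- Diazo transfer (4-acetamidobenzenesulfonyl azide, Et3N, MeCN, 0 °C to rt) at the methylene between the two ketone carbons should give methyl trans-3-diazo-6-(3-methoxy-3-oxopropyl)-2,4-dioxocyclohexane-1-carboxylate F2.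
- Slow addition of F2 to phenol 3 and Rh2(OAc)4 (cat.) in 1,2-dichloroethane at reflux should insert the rhodium carbenoid into the phenol O–H bond (O–H insertion of an α-diazo-1,3-dicarbonyl compound into a phenol).

The insertion product is 10, where the route is rejoined before step 6.

**Step 3.** Self-condensation of the chloroacetoacetate enolate (C-alkylation) may outrun O-alkylation by the hindered phenoxide.

The fallback builds the β-keto ester by acylation instead. It sets out from phenol 3.
- Alkylation with tert-butyl bromoacetate (K2CO3, acetone, reflux) should give tert-butyl 2-[2,6-dimethoxy-4-(3-methoxy-3-oxopropyl)phenoxy]acetate F3.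
- Trifluoroacetic acid in CH2Cl2 should cleave the tert-butyl ester to 2-[2,6-dimethoxy-4-(3-methoxy-3-oxopropyl)phenoxy]acetic acid F4.
- Activation with carbonyldiimidazole (CDI) in THF, then C-acylation of potassium methyl malonate in the presence of MgCl2 and Et3N with decarboxylation (Masamune-type β-keto ester synthesis), should give the β-keto ester.

That β-keto ester is 5, where the route is rejoined before step 5.

**Step 7.** Electrophilic iodination of the electron-rich ring A (or of ring B once it is aromatic) may compete, and enol ether formation or esterification may stay incomplete, giving mixtures.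

The fallback avoids electrophilic halogen. It sets out from dione 12.
- Catalytic dehydrogenation over 10% Pd/C in refluxing diglyme should give 3-[4-[4-(2-carboxyethyl)-2,6-dimethoxyphenoxy]-3,5-dihydroxyphenyl]propanoic acid F5.
- Exhaustive methylation of both phenols and both acids with Me2SO4 and K2CO3 in refluxing acetone should follow.

The methylation product is 16, where the route is rejoined before step 9.

Further compounds
F1 | step 5 | methyl trans-4-hydroxy-6-(3-methoxy-3-oxopropyl)-2-oxocyclohex-3-ene-1-carboxylate (racemic, one enantiomer drawn) | COC(=O)CC[C@@H]1CC(O)=CC(=O)[C@H]1C(=O)OC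
F2 | step 5 | methyl trans-3-diazo-6-(3-methoxy-3-oxopropyl)-2,4-dioxocyclohexane-1-carboxylate (racemic, one enantiomer drawn) | COC(=O)CC[C@@H]1CC(=O)C(=[N+]=[N-])C(=O)[C@H]1C(=O)OC
F3 | step 3 | tert-butyl 2-[2,6-dimethoxy-4-(3-methoxy-3-oxopropyl)phenoxy]acetate | COC(=O)CCc1cc(OC)c(OCC(=O)OC(C)(C)C)c(OC)c1
F4 | step 3 | 2-[2,6-dimethoxy-4-(3-methoxy-3-oxopropyl)phenoxy]acetic acid | COC(=O)CCc1cc(OC)c(OCC(=O)O)c(OC)c1
F5 | step 7 | 3-[4-[4-(2-carboxyethyl)-2,6-dimethoxyphenoxy]-3,5-dihydroxyphenyl]propanoic acid | OC(=O)CCc1cc(OC)c(Oc2c(O)cc(CCC(=O)O)cc2O)c(OC)c1
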